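Its constants belong to no real substance; the flask was simulated.

At early times in epsilon the reagent stands at 2.00 M, more than the 0.40 M of starting material, so its level can be frozen.

    starting material + reagent → open intermediate + by-product (k1 = 0.014 M⁻¹ s⁻¹)
    open intermediate ⇌ target (K2 = 1.7, k2 = 0.025 s⁻¹)
    open intermediate ⇌ isomer of the product (K3 = 2.2, k3 = 3.4 × 10⁻⁴ s⁻¹)
    open intermediate + capture agent → trapped intermediate (k4 = 0.0096 M⁻¹ s⁻¹)

| setting | epsilon | alpha | zeta | gamma |
|---|---|---|---|---|
| starting material | 0.40 M | 0.40 M (fed, over 1.00 min) | 0.40 M | 0.40 M |
| reagent | 2.00 M | 2.00 M | 2.00 M (fed, over 1.00 min) | 2.00 M |
| capture agent | 8.00 mM | 8.00 mM | 8.00 mM | 8.00 mM |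
| time | 1.0 min | 1.0 min | 1.0 min |  |
| remark | a closed flask charged with all of it at once and left for 1.0 min | a stirred flask in which starting material is dosed at a steady rate over 1.00 min without added volume, worked up at 1.0 min | a stirred flask in which reagent is dosed at a steady rate over 1.00 min without added volume, worked up at 1.0 min | a single well-mixed tank run continuously and read at steady state, 1.0 min in it on average |

- the stated concentrations are those of everything mixed, before any reaction; amounts are the same in each set-up
- the feed brings no volume worth counting
- run time (epsilon): 1.0 min

1. the set-up with the highest amount of open intermediate at the outlet or at the end, in percent of the starting material put in ("none" if the first two lie within 2 percentage points) (epsilon / alpha / zeta / gamma / none)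
2. amount of open intermediate at the outlet or at the end, in percent of the starting material put in, epsilon
3. amount of open intermediate at the outlet or at the end, in percent of the starting material put in, alpha
4. amount of open intermediate at the outlet or at the end, in percent of the starting material put in, zeta
5. amount of open intermediate at the outlet or at the end, in percent of the starting material put in, gamma

Frozen at the charge, the reagent turns the first step into a first-order loss of starting material with constant f, its rate constant times the reagent level, 0.0280 s⁻¹, so this reckoning leaves 18.6% of the starting material in epsilon after 1.0 min. Open intermediate goes to isomer and capture far more slowly than to target, so the reckoning keeps the target step. Its back constant b is 0.0147 s⁻¹; the step relaxes at λ, forward plus back, 0.0397 s⁻¹, towards a balance share of 37.0% for open intermediate. Solving making and relaxing together gives two parts: the balance share as reached by λ, 33.6%, plus a surplus of fresh intermediate, (f−b)/(λ−f) times the difference of the two decays, 10.7%. Together they make 44.3% for epsilon.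

The weak link is the frozen reagent. Under f, the time-mean share of starting material still present in epsilon is 48.4%, which puts the time-mean reagent at 1.79 M. That gives 0.0251 s⁻¹ for κ, the pseudo-first-order constant at the time-mean reagent level, and the same sum with κ yields 42.8%, less than the first figure. That number is the commitment. Alpha, fed across the run with reagent taken at its charge, is reckoned to convert about 51.6% against 77.8% reckoned for epsilon, so this reckoning prefers epsilon to alpha; zeta and gamma stay unreckoned by hand.

The forecast names epsilon, with 42.1% (40.5% to 43.5%) for epsilon, less than the hand figure of 42.8%, 33.2% for alpha, 35.2% for zeta and 32.8% for gamma: “The all-at-once batch wins because it converts about 78% against about 50–55% for either dosed run”.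

The simulation gives epsilon as best, with 41.9% for epsilon, 33.0% for alpha, 35.1% for zeta and 32.8% for gamma. In epsilon target stands at 35.2% beside that open intermediate. Reckoned for epsilon and put into the gamma tank, with its 1.0 min on average, κ gives 0.160 M of starting material, and the simulation reads 0.161 M there.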